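Ring A is numbered C1 (carboxyl-bearing carbon), C2 (aryloxy), C4 (methoxy), C6 (heptyl). Ring B is numbered C1' (ether oxygen), C2' (H), C3' (hydroxyl), C4' (carboxyl), C5' (heptyl), C6' (methoxy).

## Analysis of the target

The target 9 is a diaryl ether of two benzoic acids, joined by one oxygen between C2 of ring A and C1' of ring B. It has no fused ring and no stereocentre, so the whole problem is one of substitution pattern. Ring A is tetrasubstituted, whereas ring B is pentasubstituted, with a contiguous run C3' OH, C4' CO2H, C5' heptyl, C6' OMe, C1' OAr and a single C2'–H. Both carboxyl groups are flanked on both sides, so they are hard to esterify or saponify and are prone to protodecarboxylation; the ring B acid is in addition a salicylic acid. The C3' hydroxyl lies para to the C6' methoxy group, which makes ring B a hydroquinone monoether that oxidises easily. The difficulty is to place two identical, unfunctionalised seven-carbon chains at the most crowded positions of two different electron-rich rings, and to end with exactly one free hydroxyl among the three ring oxygens at C3', C4 and C6'. The strategy rests on one feature: each heptyl chain is ortho to the carboxyl of its own ring (C6 next to C1, C5' next to C4'), while the other ortho position of each carboxyl already carries oxygen (C2 aryloxy, C3' oxygen). Without the chains, each carboxyl therefore has exactly one ortho C–H, and the carboxyl groups of the target can act as directing groups.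

## Retrosynthetic reasoning

**9 from 8 (C3' O–CH3 bond).** The last operation is the unmasking of the C3' hydroxyl from its methyl ether. The free phenol would not survive the oxidising, silver-containing medium of the chain-installing step, because of its para relationship to the C6' methoxy group. A methyl ether is the smallest mask, is already present in the purchasable phenol 2, and keeps C3' blocked. Among the three methyl ethers of 8 it alone sits ortho to a carboxyl, so a boron Lewis acid held by that carboxyl can reach it through a six-membered chelate. The forward reaction has to cleave one of three methyl ethers and leave the diaryl ether and both acids intact.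

**8 from 4 and two equivalents of 6 (C6–CH2 and C5'–CH2 bonds).** These two bonds are the only carbon–carbon bonds outside the arenes and carboxyl groups, and both lie ortho to a carboxyl. Cutting them together uses the fact that the two chains are identical although the molecule is not symmetric, so one heptyl donor serves both rings, one equivalent per ring. The chain-free diacid 4 that results is two steps from purchasable arenes. Cutting the diaryl ether first, with the chains in place, would instead demand two separately built, fully substituted rings. The forward reaction has to activate one C–H bond per ring and couple each with a primary alkyl group that carries beta hydrogens.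

**6 from 5 (boron–fluorine exchange).** The trifluoroborate 6 is the crystalline, air-stable form of the heptyl donor and comes in one operation from the boronic acid 5.

**4 from 3 (oxidation level at the C4' carbon).** The ring B building block is available as an aldehyde, and the para-formyl group also tempers the electron-rich phenol during the copper coupling. The oxidation must precede the chain installation, because the carboxylate is the directing group.

**3 from 1 and 2 (C2–O bond of the diaryl ether).** The ether is cut on the ring A side because the bromide of 1 sits ortho to a carboxylate, which assists copper-mediated substitution. The opposite polarity would need a halide at C1' of a very electron-rich ring and a hydrogen-bonded, poorly nucleophilic ortho-hydroxy acid as the phenol partner. The forward reaction has to join the two rings without harming the aldehyde.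

## Alternatives that were turned down

Alternative 1: ring B by thermal ring expansion of the cyclobutenone A1.
- Disconnection: the C3'–C4' bond of ring B is cut, which leads back to the 4-alkenyl-4-methoxy-3-aryloxycyclobutenone A1; its aryloxy group is ring A as the benzyl ester.
- Forward key step: heating A1 cleaves the bond between the carbonyl carbon and the quaternary carbon of the four-membered ring in a four-electron electrocyclic opening, and six-electron closure of the former carbonyl carbon onto the alkene terminus (a Moore-type rearrangement) gives the phenol A2.
- For it: the crowded pentasubstituted pattern of ring B is fixed by construction, and the C3' oxygen appears directly as the free phenol. On these two points it is stronger than the chosen route, which depends on C–H cleavage at a flanked site and on a selective demethylation.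
- Against it: the key step builds only one ring, so ring A with its own heptyl chain must be made separately and attached to the four-membered ring beforehand. After the key step the silyloxymethyl group of A2 must be unmasked and oxidised in two stages to the acid, next to a free phenol on an oxidation-prone hydroquinone monoether, and the benzyl ester must still be removed.
- Comparison: the sequence is several times longer than the chosen one. The chosen route offers in its place five steps and one reaction for both chains.

Alternative 2: three-component union of an aryne, a phenoxide and carbon dioxide.
- Disconnection: the C2–O and C1–carboxyl bonds of ring A are cut, which leads to the silylaryl triflate A3 (the precursor of 3-bromo-5-methoxybenzyne A4), the ring B phenol A5 and carbon dioxide A6.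
- Forward key step: fluoride releases A4 from A3, the phenoxide of A5 adds at the aryne carbon remote from bromine, and the aryl anion captures A6 to give the acid A7.
- For it: the diaryl ether and the ring A carboxyl are formed together under mild conditions, and the distortion of A4 sets the ring A pattern. In convergence it is at least equal to the chosen route.
- Against it: the aryl anion is ortho to bromine and can expel bromide to give a second aryne, or be protonated, before it is carboxylated. The bromide of A7 then needs a separate sp2–sp3 coupling at a doubly flanked position. The pentasubstituted phenol A5, heptyl chain included, must be made on its own, so the harder ring is not addressed.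
- Comparison: more steps and three benzyl groups to remove. The chosen route offers a single solution for both chains on a core that is made in two steps.

Alternative 3: ring A by Diels–Alder reaction of an aryloxypyrone with an alkynoate.
- Disconnection: the C1–C2 and C5–C6 bonds of ring A are cut, which leads to the 6-aryloxy-4-methoxy-2-pyrone A8 and benzyl dec-2-ynoate A9.
- Forward key step: A8 adds through pyrone carbons 6 and 3 to A9, and extrusion of the lactone bridge as A6 in the same operation aromatises ring A and gives the tribenzyl-protected target A10.
- For it: the heptyl chain and the carboxyl of ring A arrive together, with the regiochemistry set by the donor pattern of the diene and without a metal. The final hydrogenolysis of three benzyl groups is unambiguous, which is cleaner than the selective demethylation of the chosen route.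
- Against it: A8 is a vinylogous aryl ester and is labile towards nucleophiles. The cycloaddition with a disubstituted alkynoate needs high temperature. A8 must be prepared from the fully substituted ring B phenol A5, so again the crowded ring with its chain has to be built by other means.
- Comparison: the key step solves the easier ring only. The chosen route offers brevity and treats both rings with the same reaction.

Key step: step 4

Remark on the chemistry: the unhindered C6–H of ring A is assumed to be alkylated before the flanked C5'–H of ring B, so the transient mono-alkylated diacid is drawn as 7; the other order would lead to the same product 8.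

## Route

Step 1
Reactants: 1 2-bromo-4-methoxybenzoic acid; 2 4-hydroxy-2,5-dimethoxybenzaldehyde
Product: 3 2-(4-formyl-2,5-dimethoxyphenoxy)-4-methoxybenzoic acid
Conditions: Cu2O (cat.), Cs2CO3, DMF, 110 °C; then aq. HCl
Reagents that add atoms: none
Why: Ullmann diaryl ether condensation; the ortho carboxylate of 1 binds monovalent copper and delivers it to the C–Br bond, so the phenoxide of 2 displaces bromide under conditions that the aldehyde (no alpha hydrogen, carbonate base) and the methyl ethers tolerate. Only one C–Br bond and one phenol are present, so no selectivity question arises.

Step 2
Reactants: 3 2-(4-formyl-2,5-dimethoxyphenoxy)-4-methoxybenzoic acid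
Product: 4 2-(4-carboxy-2,5-dimethoxyphenoxy)-4-methoxybenzoic acid
Conditions: NaClO2, NaH2PO4, 2-methyl-2-butene, t-BuOH/H2O, 0 °C to rt
Reagents that add atoms: sodium chlorite, [Na+].[O-]Cl=O
Why: Pinnick oxidation; chlorous acid adds to the aldehyde and fragments to the carboxylic acid, and the alkene scavenger removes the hypochlorite by-product before it can chlorinate the electron-rich rings. The diaryl ether, the methyl ethers and the existing carboxyl are inert.

Step 3
Reactants: 5 heptylboronic acid
Product: 6 potassium heptyltrifluoroborate
Conditions: KHF2, MeOH/H2O, rt; recrystallisation from acetone/Et2O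
Reagents that add atoms: potassium hydrogen difluoride, [K+].F[H-]F
Why: Fluoride exchange at boron converts the boronic acid into the tetracoordinate trifluoroborate salt, a crystalline, air-stable heptyl donor that can be weighed accurately and releases its alkyl group slowly under the coupling conditions.

Step 4
Reactants: 4 2-(4-carboxy-2,5-dimethoxyphenoxy)-4-methoxybenzoic acid; 6 potassium heptyltrifluoroborate (first equivalent, for ring A)
Product: 8 2-(4-carboxy-3-heptyl-2,5-dimethoxyphenoxy)-6-heptyl-4-methoxybenzoic acid, via ring A mono-heptyl diacid 7 (not isolated)
Conditions: 6 (two equivalents consumed, used in excess), Pd(OAc)2 (cat.), Ac-Leu-OH (cat.), Ag2CO3 (excess), 1,4-benzoquinone (cat.), t-BuOH, 90 °C; then aq. HCl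
Reagents that add atoms: potassium heptyltrifluoroborate 6 (second equivalent, for ring B), CCCCCCC[B-](F)(F)F.[K+]
Why: After exchange of acetate for the substrate carboxylate, divalent palladium carrying the N-acetyl amino acid ligand cleaves the only ortho C–H bond of that ring by concerted metalation and deprotonation, with the N-acetyl group as the internal base, and gives a five-membered carboxylate palladacycle. The heptyl group then passes from boron of 6 to palladium, and reductive elimination, assisted by coordinated benzoquinone, forms the aryl–heptyl bond and zerovalent palladium, which Ag2CO3 returns to the divalent state. The closest known reaction type is the ligand-accelerated Pd(OAc)2-catalysed ortho C–H alkylation of benzoic acids with primary alkyltrifluoroborates, run here twice in one flask, so that each molecule of 4 takes up two equivalents of 6 and two oxidative turnovers. No ring is closed and no stereocentre is formed. The step needs site selectivity, and the substrate supplies it: on ring A the carboxylate has C2 blocked by the aryloxy group and only C6–H free, on ring B it has C3' blocked by methoxy and only C5'–H free, so neither regioisomers nor over-alkylation can arise, and C3, C5 and C2' lie outside the reach of a five-membered palladacycle. The open C6–H should react first to give 7, which then takes up the second equivalent of 6 more slowly at the C5'–H between carboxyl and methoxy, hence the excess of 6 and of oxidant. Beta-hydride loss from the heptyl–palladium species is the competing path; the chelating amino acid ligand occupies the site this needs and speeds the productive steps.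

Step 5
Reactants: 8 2-(4-carboxy-3-heptyl-2,5-dimethoxyphenoxy)-6-heptyl-4-methoxybenzoic acid
Product: 9 2-(4-carboxy-3-heptyl-5-hydroxy-2-methoxyphenoxy)-6-heptyl-4-methoxybenzoic acid
Conditions: BCl3 (excess), CH2Cl2, −78 °C to 0 °C; then H2O
Reagents that add atoms: none
Why: Chelation-controlled Lewis acid ether cleavage; boron bound to the ring B carboxyl closes a six-membered chelate with the C3' methoxy oxygen and activates that methyl group for SN2 attack by chloride. The C4 and C6' methyl ethers have no such template, and the corresponding chelate on ring A holds only the diaryl ether oxygen, which cannot be dealkylated; aqueous work-up then releases the phenol and both acids.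

## Compound list

1 | 2-bromo-4-methoxybenzoic acid | COc1ccc(C(=O)O)c(Br)c1 | starting material
2 | 4-hydroxy-2,5-dimethoxybenzaldehyde | COc1cc(C=O)c(OC)cc1O | starting material
3 | 2-(4-formyl-2,5-dimethoxyphenoxy)-4-methoxybenzoic acid | COc1ccc(C(=O)O)c(Oc2cc(OC)c(C=O)cc2OC)c1 | intermediate
4 | 2-(4-carboxy-2,5-dimethoxyphenoxy)-4-methoxybenzoic acid | COc1ccc(C(=O)O)c(Oc2cc(OC)c(C(=O)O)cc2OC)c1 | intermediate
5 | heptylboronic acid | CCCCCCCB(O)O | starting material
6 | potassium heptyltrifluoroborate | CCCCCCC[B-](F)(F)F.[K+] | intermediate
7 | 2-(4-carboxy-2,5-dimethoxyphenoxy)-6-heptyl-4-methoxybenzoic acid (ring A mono-heptyl diacid, not isolated) | CCCCCCCc1cc(OC)cc(Oc2cc(OC)c(C(=O)O)cc2OC)c1C(=O)O | intermediate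
8 | 2-(4-carboxy-3-heptyl-2,5-dimethoxyphenoxy)-6-heptyl-4-methoxybenzoic acid | CCCCCCCc1cc(OC)cc(Oc2cc(OC)c(C(=O)O)c(CCCCCCC)c2OC)c1C(=O)O | intermediate
9 | 2-(4-carboxy-3-heptyl-5-hydroxy-2-methoxyphenoxy)-6-heptyl-4-methoxybenzoic acid | CCCCCCCc1cc(OC)cc(Oc2cc(O)c(C(=O)O)c(CCCCCCC)c2OC)c1C(=O)O | target

## Step count and least certain steps

Total step count: 5. Longest linear sequence: 4 steps (steps 1, 2, 4 and 5); step 3 is a one-step side branch.

**Step 4 (key step).**
- Most likely failures: incomplete alkylation at the C5'–H of ring B, so that the reaction stalls after the first heptyl transfer, because concerted metalation is slow at a position flanked by carboxyl and methoxy; beta-hydride loss from the heptyl–palladium species, which uses up 6 and returns unalkylated arene; silver-assisted protodecarboxylation of the doubly ortho-substituted acids once they have formed at 90 °C.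
- Fallback: the chain is built in two stages without silver and without an alkyl–metal species that carries beta hydrogens. It sets out from 4. Carboxylate-directed ortho C–H allylation of both rings with allyl acetate ([Ru(p-cymene)Cl2]2, K3PO4, 50 °C; alkene insertion, then beta-acetoxy elimination) should give 2-[4-carboxy-2,5-dimethoxy-3-(prop-2-en-1-yl)phenoxy]-4-methoxy-6-(prop-2-en-1-yl)benzoic acid F1. Cross metathesis of both allyl groups with excess 1-hexene (second-generation Grubbs catalyst, CH2Cl2, 40 °C) should give the bis(hept-2-enyl) diacid F2. Hydrogenation (H2, Pd/C, EtOAc) then comes back to the route at 8.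

**Step 5.**
- Most likely failures: loss of site selectivity in the ether cleavage, with competing dealkylation at C6' (the neighbouring ether oxygen offers a second, weaker binding site) or at C4 on warming, because a boron-bound free acid may be a poorer template than a carbonyl group; acid-promoted decarboxylation of the ring B salicylic acid during work-up.
- Fallback: the demethylation is run on esters, where carbonyl chelation is the better-established mode. It sets out from 8. Alkylation of both carboxylates (benzyl bromide, K2CO3, DMF) should give the dibenzyl ester F3. BCl3 in CH2Cl2 at −78 °C should then cleave the C3' methyl ether to the phenol dibenzyl ester F4; any benzyl ester lost at this point only anticipates the next operation. Hydrogenolysis (H2, Pd/C, EtOAc) comes back to the route at 9.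

**Step 1.**
- Most likely failures: slow C–O bond formation, because the phenoxide of 2 is weakened by the para-formyl group and hindered by the ortho methoxy group; reductive loss of bromine or hydroxylation of 1 at the temperature required.
- Fallback: the carboxylate-assisted copper reaction is replaced by a palladium-catalysed cross-coupling of the ester. It sets out from 1 and 2. Esterification of 1 (MeI, K2CO3, DMF) gives methyl 2-bromo-4-methoxybenzoate F5. C–O coupling with 2 (Pd(OAc)2, t-BuXPhos, K3PO4, toluene, 100 °C) should give methyl 2-(4-formyl-2,5-dimethoxyphenoxy)-4-methoxybenzoate F6. Saponification of this singly ortho-substituted ester (LiOH, THF/H2O, rt) comes back to the route at 3.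

## Further compounds

F1 | step 4 | 2-[4-carboxy-2,5-dimethoxy-3-(prop-2-en-1-yl)phenoxy]-4-methoxy-6-(prop-2-en-1-yl)benzoic acid | C=CCc1cc(OC)cc(Oc2cc(OC)c(C(=O)O)c(CC=C)c2OC)c1C(=O)O
F2 | step 4 | 2-[4-carboxy-3-[(E)-hept-2-en-1-yl]-2,5-dimethoxyphenoxy]-6-[(E)-hept-2-en-1-yl]-4-methoxybenzoic acid (major alkene isomer expected) | CCCC/C=C/Cc1cc(OC)cc(Oc2cc(OC)c(C(=O)O)c(C/C=C/CCCC)c2OC)c1C(=O)O
F3 | step 5 | benzyl 2-[4-(benzyloxycarbonyl)-3-heptyl-2,5-dimethoxyphenoxy]-6-heptyl-4-methoxybenzoate | CCCCCCCc1cc(OC)cc(Oc2cc(OC)c(C(=O)OCc3ccccc3)c(CCCCCCC)c2OC)c1C(=O)OCc1ccccc1
F4 | step 5 | benzyl 2-[4-(benzyloxycarbonyl)-3-heptyl-5-hydroxy-2-methoxyphenoxy]-6-heptyl-4-methoxybenzoate | CCCCCCCc1cc(OC)cc(Oc2cc(O)c(C(=O)OCc3ccccc3)c(CCCCCCC)c2OC)c1C(=O)OCc1ccccc1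
F5 | step 1 | methyl 2-bromo-4-methoxybenzoate | COC(=O)c1ccc(OC)cc1Br
F6 | step 1 | methyl 2-(4-formyl-2,5-dimethoxyphenoxy)-4-methoxybenzoate | COC(=O)c1ccc(OC)cc1Oc1cc(OC)c(C=O)cc1OC
A1 | alternative 1 | benzyl 2-[(4-{1-[(tert-butyldimethylsilyl)oxy]dec-2-en-3-yl}-4-methoxy-3-oxocyclobut-1-en-1-yl)oxy]-6-heptyl-4-methoxybenzoate (racemic, alkene geometry not fixed) | CCCCCCCC(=CCO[Si](C)(C)C(C)(C)C)C1(OC)C(=O)C=C1Oc1cc(OC)cc(CCCCCCC)c1C(=O)OCc1ccccc1
A2 | alternative 1 | benzyl 2-[4-({[tert-butyl(dimethyl)silyl]oxy}methyl)-3-heptyl-5-hydroxy-2-methoxyphenoxy]-6-heptyl-4-methoxybenzoate | CCCCCCCc1cc(OC)cc(Oc2cc(O)c(CO[Si](C)(C)C(C)(C)C)c(CCCCCCC)c2OC)c1C(=O)OCc1ccccc1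
A3 | alternative 2 | 2-bromo-4-methoxy-6-(trimethylsilyl)phenyl trifluoromethanesulfonate | COc1cc(Br)c(OS(=O)(=O)C(F)(F)F)c([Si](C)(C)C)c1
A4 | alternative 2 | 3-bromo-5-methoxybenzyne (3-bromo-5-methoxy-1,2-didehydrobenzene) | COC1=CC#CC(Br)=C1
A5 | alternative 2 | benzyl 6-(benzyloxy)-2-heptyl-4-hydroxy-3-methoxybenzoate | CCCCCCCc1c(OC)c(O)cc(OCc2ccccc2)c1C(=O)OCc1ccccc1
A6 | alternative 2 | carbon dioxide | O=C=O
A7 | alternative 2 | 2-{5-(benzyloxy)-4-[(benzyloxy)carbonyl]-3-heptyl-2-methoxyphenoxy}-6-bromo-4-methoxybenzoic acid | COc1cc(Br)c(C(=O)O)c(Oc2cc(OCc3ccccc3)c(C(=O)OCc3ccccc3)c(CCCCCCC)c2OC)c1
A8 | alternative 3 | benzyl 6-(benzyloxy)-2-heptyl-3-methoxy-4-[(4-methoxy-2-oxo-2H-pyran-6-yl)oxy]benzoate | COc1cc(=O)oc(Oc2cc(OCc3ccccc3)c(C(=O)OCc3ccccc3)c(CCCCCCC)c2OC)c1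
A9 | alternative 3 | benzyl dec-2-ynoate | CCCCCCCC#CC(=O)OCc1ccccc1
A10 | alternative 3 | benzyl 2-{5-(benzyloxy)-4-[(benzyloxy)carbonyl]-3-heptyl-2-methoxyphenoxy}-6-heptyl-4-methoxybenzoate | CCCCCCCc1cc(OC)cc(Oc2cc(OCc3ccccc3)c(C(=O)OCc3ccccc3)c(CCCCCCC)c2OC)c1C(=O)OCc1ccccc1
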